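**Retrosynthetic overview**
1. The aliphatic acetate goes on last, at the only non-phenolic OH of the triphenolic tetrahydrofuran alcohol. No protecting groups remain at that stage.
2. The key disconnection is the ring O–C2 (benzylic) bond. The tetrahydrofuran comes from an open-chain (2R,3R)-2,3-dibenzylbutane-1,4-diol by catechol-selective dehydrogenative cycloetherification (C–H + O–H to C–O), which also sets C2.
3. The diol comes from hydride reduction of a trans-3,4-dibenzyl-5-menthyloxybutyrolactone, after sulfur and benzyl groups are removed in one operation.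
4. That lactone comes from a one-flask, three-component coupling of an aryl dithioacetal anion, a chiral 5-menthyloxybutenolide and a benzylic chloride. This sets C3 and C4.
5. Ring order: the bought butenolide ring serves only as a stereochemical template and is opened in step 4. The one ring that is built, the tetrahydrofuran, is closed in step 5.

Assumption: the chiral butenolide and the benzylic chloride are bought as catalogue chemicals.

**Step 1**
Reactants: 1 4-(benzyloxy)-3-methoxybenzaldehyde (O-benzylvanillin); 2 thiophenol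
Product: 3 1-(benzyloxy)-4-[bis(phenylsulfanyl)methyl]-2-methoxybenzene
Conditions: PhSH (2.1 equiv), BF3·OEt2 (0.2 equiv), CH2Cl2, 0 °C to rt
Reagents that add atoms: thiophenol 2, Sc1ccccc1
Why: Lewis-acid-catalysed dithioacetalisation of an aromatic aldehyde turns the aldehyde carbon into an acidic C–H (umpolung) that later becomes the benzylic CH2, and no stereocentre is formed.

**Step 2**
Reactants: 3 1-(benzyloxy)-4-[bis(phenylsulfanyl)methyl]-2-methoxybenzene; 4 (5R)-5-(l-menthyloxy)furan-2(5H)-one; 5 3,4-bis(benzyloxy)benzyl chloride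
Product: 8 (3R,4R,5R)-3-[3,4-bis(benzyloxy)benzyl]-4-{[4-(benzyloxy)-3-methoxyphenyl]bis(phenylsulfanyl)methyl}-5-(l-menthyloxy)dihydrofuran-2(3H)-one, via lithiated thioacetal 6 (not isolated), via lithium enolate 7 (not isolated)
Conditions: n-BuLi (1.05 equiv), THF, −78 °C, 30 min; add 4, −78 °C, 1 h; add 5 (1.2 equiv), Bu4NI (10 mol %), DMPU (4 equiv), −78 °C to 0 °C; aq NH4Cl
Reagents that add atoms: none
Why: In this tandem Michael addition–enolate alkylation on a γ-alkoxybutenolide, the soft sulfur-stabilised carbanion adds 1,4 anti to the menthyloxy group (sets C4 as R), and the resulting enolate is benzylated anti to the bulky new C4 substituent (sets C3 as R).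

**Step 3**
Reactants: 8 (3R,4R,5R)-3-[3,4-bis(benzyloxy)benzyl]-4-{[4-(benzyloxy)-3-methoxyphenyl]bis(phenylsulfanyl)methyl}-5-(l-menthyloxy)dihydrofuran-2(3H)-one
Product: 9 (3R,4R,5R)-3-(3,4-dihydroxybenzyl)-4-(4-hydroxy-3-methoxybenzyl)-5-(l-menthyloxy)dihydrofuran-2(3H)-one
Conditions: Raney Ni (W-2, large excess), H2 (1 atm), EtOH–THF, 60 °C
Reagents that add atoms: none
Why: Raney nickel hydrogenolysis (Mozingo-type desulfurisation) cleaves both C–S bonds and, under H2, the three aryl benzyl ethers in the same operation, while the lactone, the acetal, the methyl ether and the three stereocentres are untouched.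

**Step 4**
Reactants: 9 (3R,4R,5R)-3-(3,4-dihydroxybenzyl)-4-(4-hydroxy-3-methoxybenzyl)-5-(l-menthyloxy)dihydrofuran-2(3H)-one
Product: 10 (2R,3R)-2-(3,4-dihydroxybenzyl)-3-(4-hydroxy-3-methoxybenzyl)butane-1,4-diol
Conditions: LiAlH4 (6 equiv), THF, 0 °C to reflux; 1 M HCl work-up
Reagents that add atoms: none
Why: In this hydride reduction of a pseudo-ester, the lactone carbonyl is reduced and the released hemiacetal alkoxide expels mentholate to give an aldehyde that is reduced at once, so both termini become CH2OH and the two stereocentres are carried over unchanged.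

**Step 5**
Reactants: 10 (2R,3R)-2-(3,4-dihydroxybenzyl)-3-(4-hydroxy-3-methoxybenzyl)butane-1,4-diol
Product: 13 4-[(2S,3R,4R)-4-(4-hydroxy-3-methoxybenzyl)-3-(hydroxymethyl)tetrahydrofuran-2-yl]benzene-1,2-diol, via ortho-quinone 11 (not isolated), via hydroxy quinone methide 12 (not isolated)
Conditions: Ag2O (1.05 equiv), 4 Å MS, MeCN (0.01 M), 0 °C, dark, 15 min; filter through Celite under Ar; Bu4N[(PhO)2PO2] (10 mol %), 0 °C to rt, 2 h
Reagents that add atoms: none
Why: Proposed new method: catechol-selective dehydrogenative cycloetherification through a quinone to quinone-methide tautomerisation relay. Ag2O (monovalent silver) oxidises only the catechol, whose two-electron potential lies well below that of the guaiacol ring, to ortho-quinone 11 within minutes, and it is filtered off so that no oxidant is present when the product catechol appears. The benzylic C–H of 11 is the γ-position of a vinylogous 1,2-dione, so the weakly basic, non-nucleophilic diphenyl phosphate anion acts as a proton shuttle (C–H to O) and gives the 2-hydroxy-para-quinone methide 12. The CH2OH group on the neighbouring stereocentre then adds 5-exo-trig to the methide carbon (1,6-oxa-Michael), driven by rearomatisation to the catechol, whereas the other CH2OH could only form an oxetane and stays free. The new C2 centre is set as S (2,3-trans) by minimised A(1,3) strain in the closure and by reversibility of the oxa-Michael step under the weak base, and the absence of acid avoids Friedel–Crafts closure to the aryltetralin. The closest known reaction types are the DDQ- or Ag2O-mediated oxidative cyclisation of 4-hydroxybenzyl compounds via para-quinone methides and the ortho-quinone to quinone-methide tautomerisation of 4-alkylcatechols with capture by water or methanol. Preparative intramolecular alcohol capture to a 2-aryltetrahydrofuran, with discrimination between a catechol and a guaiacol ring, has not been shown.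

**Step 6**
Reactants: 13 4-[(2S,3R,4R)-4-(4-hydroxy-3-methoxybenzyl)-3-(hydroxymethyl)tetrahydrofuran-2-yl]benzene-1,2-diol; 14 vinyl acetate
Product: 15 [(2S,3R,4R)-2-(3,4-dihydroxyphenyl)-4-(4-hydroxy-3-methoxybenzyl)tetrahydrofuran-3-yl]methyl acetate (target)
Conditions: immobilised Candida antarctica lipase B, vinyl acetate (5 equiv), acetone, 40 °C, Ar
Reagents that add atoms: vinyl acetate 14, C=COC(C)=O
Why: In this lipase-catalysed irreversible transesterification, the serine hydrolase acylates the primary aliphatic alcohol but not the three phenols, the leaving enol tautomerises to acetaldehyde, and the neutral medium spares the acid-sensitive 2-aryltetrahydrofuran and the catechol, so no stereocentre is touched.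

**Compound list**
1 | 4-(benzyloxy)-3-methoxybenzaldehyde (O-benzylvanillin) | COc1cc(C=O)ccc1OCc1ccccc1 | starting material
2 | thiophenol | Sc1ccccc1 | starting material
3 | 1-(benzyloxy)-4-[bis(phenylsulfanyl)methyl]-2-methoxybenzene | COc1cc(C(Sc2ccccc2)Sc2ccccc2)ccc1OCc1ccccc1 | intermediate
4 | (5R)-5-{[(1R,2S,5R)-2-isopropyl-5-methylcyclohexyl]oxy}furan-2(5H)-one, i.e. (5R)-5-(l-menthyloxy)furan-2(5H)-one | O=C1O[C@@H](O[C@@H]2C[C@H](C)CC[C@H]2C(C)C)C=C1 | starting material
5 | 3,4-bis(benzyloxy)benzyl chloride | ClCc1ccc(OCc2ccccc2)c(OCc2ccccc2)c1 | starting material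
6 | [4-(benzyloxy)-3-methoxyphenyl]bis(phenylsulfanyl)methyllithium | [Li]C(Sc1ccccc1)(Sc1ccccc1)c1ccc(OCc2ccccc2)c(OC)c1 | intermediate
7 | lithium enolate of the (4R,5R)-Michael adduct (C2–OLi, C2=C3) | [Li]OC1=C[C@@H](C(Sc2ccccc2)(Sc2ccccc2)c2ccc(OCc3ccccc3)c(OC)c2)[C@H](O[C@@H]2C[C@H](C)CC[C@H]2C(C)C)O1 | intermediate
8 | (3R,4R,5R)-3-[3,4-bis(benzyloxy)benzyl]-4-{[4-(benzyloxy)-3-methoxyphenyl]bis(phenylsulfanyl)methyl}-5-(l-menthyloxy)dihydrofuran-2(3H)-one | O=C1O[C@@H](O[C@@H]2C[C@H](C)CC[C@H]2C(C)C)[C@H](C(Sc2ccccc2)(Sc2ccccc2)c2ccc(OCc3ccccc3)c(OC)c2)[C@H]1Cc1ccc(OCc2ccccc2)c(OCc2ccccc2)c1 | intermediate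
9 | (3R,4R,5R)-3-(3,4-dihydroxybenzyl)-4-(4-hydroxy-3-methoxybenzyl)-5-(l-menthyloxy)dihydrofuran-2(3H)-one | O=C1O[C@@H](O[C@@H]2C[C@H](C)CC[C@H]2C(C)C)[C@H](Cc2ccc(O)c(OC)c2)[C@H]1Cc1ccc(O)c(O)c1 | intermediate
10 | (2R,3R)-2-(3,4-dihydroxybenzyl)-3-(4-hydroxy-3-methoxybenzyl)butane-1,4-diol | COc1cc(C[C@@H](CO)[C@H](CO)Cc2ccc(O)c(O)c2)ccc1O | intermediate
11 | 4-[(2R,3R)-4-hydroxy-2-(hydroxymethyl)-3-(4-hydroxy-3-methoxybenzyl)butyl]cyclohexa-3,5-diene-1,2-dione | COc1cc(C[C@@H](CO)[C@H](CO)CC2=CC(=O)C(=O)C=C2)ccc1O | intermediate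
12 | 2-hydroxy-4-alkylidenecyclohexa-2,5-dien-1-one tautomer of 11 (same two stereocentres as 10, alkene geometry not fixed) | COc1cc(C[C@@H](CO)[C@H](CO)C=C2C=CC(=O)C(O)=C2)ccc1O | intermediate
13 | 4-[(2S,3R,4R)-4-(4-hydroxy-3-methoxybenzyl)-3-(hydroxymethyl)tetrahydrofuran-2-yl]benzene-1,2-diol | COc1cc(C[C@H]2CO[C@H](c3ccc(O)c(O)c3)[C@H]2CO)ccc1O | intermediate
14 | vinyl acetate | C=COC(C)=O | starting material
15 | [(2S,3R,4R)-2-(3,4-dihydroxyphenyl)-4-(4-hydroxy-3-methoxybenzyl)tetrahydrofuran-3-yl]methyl acetate | COc1cc(C[C@H]2CO[C@H](c3ccc(O)c(O)c3)[C@H]2COC(C)=O)ccc1O | target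

**Total step count:** 6. **Longest linear sequence:** 6 (1 → 3 → 8 → 9 → 10 → 13 → 15).

**Three steps most likely to fail**

*Step 5 (the new reaction).*
- The ortho-quinone 11 may dimerise.
- An alcohol may add to the quinone ring of 11 instead of to the methide carbon.
- 11 may exchange redox state with product 13.
- 12 may close onto the guaiacyl ring to give the aryltetralin.

The fallback uses known chemistry only. It sets out from enolate 7 (made from 3 and 4 as in step 2) and comes back at 13. Enolate 7 is trapped at −78 °C with commercial 3,4-bis(benzyloxy)benzaldehyde (tandem Michael–aldol) to give the hydroxy dithioacetal lactone F1 as carbinol epimers. NiCl2·6H2O/NaBH4 in MeOH–THF at 0 °C removes sulfur but keeps the benzyl ethers and the carbinol, giving the hydroxy lactone F2. LiAlH4 in THF then gives the tri-O-benzyl triol F3. Catalytic camphorsulfonic acid in CH2Cl2 at 0 °C ionises either carbinol epimer to the para-alkoxybenzyl cation, which closes to the 2,3-trans tri-O-benzyl tetrahydrofuran alcohol F4. Brief hydrogenolysis (H2, Pd/C, EtOAc, 1 atm) gives 13.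

*Step 2 (three-component coupling).*
- The hindered enolate 7 may undergo retro-Michael loss of the dithioacetal anion on warming.
- 7 may react too slowly with the benzylic chloride.

The fallback sets out from 7 and comes back at 9. It decouples the two bond formations and removes sulfur before the alkylation. Enolate 7 is quenched with aq NH4Cl to give the protonated Michael adduct F5. NiCl2·6H2O/NaBH4 gives the monobenzyl menthyloxy lactone F6. The enolate of F6 (LDA, THF, −78 °C) is unhindered and cannot fragment, so it can be warmed to rt with 5 and Bu4NI to give the trans tri-O-benzyl dibenzyl lactone F7. H2, Pd/C in EtOAc–EtOH then gives 9.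

*Step 6 (chemoselective acetylation).*
- The CH2OH group is flanked by two ring substituents and may be a slow lipase substrate.
- The catechol limits the use of harsher acylating conditions.

The fallback sets out from 13 and comes back at 15. Exhaustive acetylation (Ac2O, pyridine, rt) gives the tetraacetate F8. NH4OAc in aqueous MeOH at rt then methanolyses only the three aryl acetates, whose phenoxides are much better leaving groups, and leaves the alkyl acetate of 15.

**Further compounds**
F1 | step 5 | hydroxy dithioacetal lactone: (3S,4R,5R)-3-{[3,4-bis(benzyloxy)phenyl](hydroxy)methyl}-4-{[4-(benzyloxy)-3-methoxyphenyl]bis(phenylsulfanyl)methyl}-5-(l-menthyloxy)dihydrofuran-2(3H)-one, carbinol epimers | O=C1O[C@@H](O[C@@H]2C[C@H](C)CC[C@H]2C(C)C)[C@H](C(Sc2ccccc2)(Sc2ccccc2)c2ccc(OCc3ccccc3)c(OC)c2)[C@H]1C(O)c1ccc(OCc2ccccc2)c(OCc2ccccc2)c1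
F2 | step 5 | hydroxy lactone: (3S,4R,5R)-3-{[3,4-bis(benzyloxy)phenyl](hydroxy)methyl}-4-[4-(benzyloxy)-3-methoxybenzyl]-5-(l-menthyloxy)dihydrofuran-2(3H)-one, carbinol epimers | O=C1O[C@@H](O[C@@H]2C[C@H](C)CC[C@H]2C(C)C)[C@H](Cc2ccc(OCc3ccccc3)c(OC)c2)[C@H]1C(O)c1ccc(OCc2ccccc2)c(OCc2ccccc2)c1
F3 | step 5 | tri-O-benzyl triol: (2R,3R)-2-{[3,4-bis(benzyloxy)phenyl](hydroxy)methyl}-3-[4-(benzyloxy)-3-methoxybenzyl]butane-1,4-diol, carbinol epimers | COc1cc(C[C@@H](CO)[C@H](CO)C(O)c2ccc(OCc3ccccc3)c(OCc3ccccc3)c2)ccc1OCc1ccccc1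
F4 | step 5 | tri-O-benzyl tetrahydrofuran alcohol: {(2S,3R,4R)-2-[3,4-bis(benzyloxy)phenyl]-4-[4-(benzyloxy)-3-methoxybenzyl]tetrahydrofuran-3-yl}methanol | COc1cc(C[C@H]2CO[C@H](c3ccc(OCc4ccccc4)c(OCc4ccccc4)c3)[C@H]2CO)ccc1OCc1ccccc1
F5 | step 2 | protonated Michael adduct: (4R,5R)-4-{[4-(benzyloxy)-3-methoxyphenyl]bis(phenylsulfanyl)methyl}-5-(l-menthyloxy)dihydrofuran-2(3H)-one | O=C1O[C@@H](O[C@@H]2C[C@H](C)CC[C@H]2C(C)C)[C@H](C(Sc2ccccc2)(Sc2ccccc2)c2ccc(OCc3ccccc3)c(OC)c2)C1
F6 | step 2 | monobenzyl menthyloxy lactone: (4R,5R)-4-[4-(benzyloxy)-3-methoxybenzyl]-5-(l-menthyloxy)dihydrofuran-2(3H)-one | O=C1O[C@@H](O[C@@H]2C[C@H](C)CC[C@H]2C(C)C)[C@H](Cc2ccc(OCc3ccccc3)c(OC)c2)C1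
F7 | step 2 | tri-O-benzyl dibenzyl lactone: (3R,4R,5R)-3-[3,4-bis(benzyloxy)benzyl]-4-[4-(benzyloxy)-3-methoxybenzyl]-5-(l-menthyloxy)dihydrofuran-2(3H)-one | O=C1O[C@@H](O[C@@H]2C[C@H](C)CC[C@H]2C(C)C)[C@H](Cc2ccc(OCc3ccccc3)c(OC)c2)[C@H]1Cc1ccc(OCc2ccccc2)c(OCc2ccccc2)c1
F8 | step 6 | tetraacetate: {(2S,3R,4R)-2-(3,4-diacetoxyphenyl)-4-(4-acetoxy-3-methoxybenzyl)tetrahydrofuran-3-yl}methyl acetate | COc1cc(C[C@H]2CO[C@H](c3ccc(OC(C)=O)c(OC(C)=O)c3)[C@H]2COC(C)=O)ccc1OC(C)=O
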